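**Retrosynthetic overview**
- Feature: the only ring, the six-membered carbocycle C1–C6, carries oxygen on C1, C2, C4 and C5. It is therefore two vicinal C(O)–C(O) pairs (C1–C2 and C4–C5) bridged by C3 (nonadecyl) and C6 (H), i.e. the mono-methyl ether of a tautomer of a 3-alkylcyclohexane-1,2,4,5-tetraone.
- Last cut: the O-methyl group at C5, back to 2,5-dihydroxy-3-nonadecyl-1,4-benzoquinone. The chain on C3 decides which hydroxyl is etherified.
- Key cut: C3–C4 and C5–C6, which opens the only ring into tricosane-2,3-dione (C6–C1–C2–C3 plus chain) and diethyl oxalate (C4–C5). In the forward sense this is a 4C + 2C double Claisen annulation that needs no redox change.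
- The diketone goes back to tricos-2-yne (alkyne oxidation), and the alkyne to propyne and 1-bromoicosane (acetylide alkylation).

Key step: step 3

Remark: the target has no stereocentre and no stereogenic double bond, so no step has to control configuration. Ring numbering used throughout: C1 (C=O), C2 (OH), C3 (nonadecyl), C4 (C=O), C5 (OMe), C6 (H).

**Step 1**
Reactants: 1 propyne; 2 icosyl bromide (1-bromoicosane)
Product: 4 tricos-2-yne, via prop-1-ynyllithium 3 (not isolated)
Conditions: 1 (excess), n-BuLi, THF, −78 °C; then 2, DMPU, −78 °C to rt
Reagents that add atoms: none
Why: SN2 alkylation of a lithium acetylide with an unhindered primary bromide is a standard C(sp)–C(sp3) coupling, DMPU loosens the acetylide aggregates, and keeping propyne in excess over n-BuLi avoids a second metalation at the propargylic methyl group.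

**Step 2**
Reactants: 4 tricos-2-yne
Product: 5 tricosane-2,3-dione
Conditions: RuCl3·3H2O (2 mol %), NaIO4 (2.2 equiv), NaHCO3, CH2Cl2–MeCN–H2O, 0 °C to rt, short reaction time
Reagents that add atoms: sodium periodate, [Na+].[O-]I(=O)(=O)=O (its oxygen is passed on through RuO4, O=[Ru](=O)(=O)=O)
Why: RuO4-catalysed oxidation of an internal alkyne to the 1,2-diketone proceeds by cycloaddition of RuO4 to the triple bond, collapse of the ruthenate ester and reoxidation by periodate, the saturated chain is inert, and buffering with a short contact time should hold back C–C cleavage.

**Step 3**
Reactants: 5 tricosane-2,3-dione; 6 diethyl oxalate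
Product: 9 2,5-dihydroxy-3-nonadecyl-1,4-benzoquinone, via ethyl 2,4,5-trioxopentacosanoate 7 (not isolated), via disodium quinonediolate 8 (not isolated)
Conditions: 6 (3 equiv), NaOEt (4 equiv), THF–EtOH, Ar, 0 °C, 5 in THF added slowly by syringe pump; then reflux; then aq. HCl
Reagents that add atoms: none
Why: Proposed new method: ethoxide enolises 5 at its methyl carbon, this enolate acylates one ester group of the non-enolisable oxalate 6 (bond C5–C6) to give trioxo ester 7, which is held as its stabilised enolate, and a second reversible deprotonation at the chain-bearing methylene lets that carbon attack the remaining ester (bond C3–C4). The closest known reaction types are the double Claisen condensation of diethyl oxalate with dialkyl ketones to cyclopentane-1,2,4-triones and the alkoxide-mediated self-condensation of 2-oxoalkanoates to 3,6-dialkyl-2,5-dihydroxybenzoquinones, which runs through the same kind of 2,4,5-trioxo ester, so that what is new is an acyclic enolisable 1,2-diketone as the four-carbon partner. The one ring closes by a 6-(enolendo)-exo-trig Dieckmann-type acylation, a favoured mode, because both carbons of the attacking enolate (C2=C3) become ring members, and proton exchange in ethanol lets the C5–C6–C1 enolate leave its chelated U shape for the W shape that brings C3 and C4 together while sodium bridges the vicinal oxygen pairs. No stereocentre is created. Every C–C bond formation is reversible, but the cyclohexane-1,2,4,5-tetraone tautomerises and is deprotonated twice to the bis(vinylogous carboxylate) 8, a sink that should draw the equilibria to the ring. The step needs cross-acylation to win over aldol self-condensation and benzilic-type rearrangement of 5, which is secured by keeping free 5 very dilute against base and excess 6, and regiochemistry is not at stake because 5 has only two enolisable carbons and both must react, in either order, to give the same ring.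

**Step 4**
Reactants: 9 2,5-dihydroxy-3-nonadecyl-1,4-benzoquinone
Product: 10 irisoquin-C (2-hydroxy-5-methoxy-3-nonadecyl-1,4-benzoquinone)
Conditions: MeOH–CH2Cl2, conc. H2SO4 (cat.), reflux
Reagents that add atoms: methanol, CO
Why: In this acid-catalysed vinylogous Fischer esterification methanol adds to C5 of the protonated HO–C5=C6–C1=O unit and water is lost, whereas the same addition at C2 is blocked by the chain on the neighbouring C3, in line with the general inertness of 3-alkyl-2-hydroxyquinones to this exchange.

**Compound list**
1 | propyne | CC#C | starting material
2 | 1-bromoicosane (icosyl bromide) | CCCCCCCCCCCCCCCCCCCCBr | starting material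
3 | prop-1-ynyllithium | [Li]C#CC | intermediate
4 | tricos-2-yne | CCCCCCCCCCCCCCCCCCCCC#CC | intermediate
5 | tricosane-2,3-dione | CCCCCCCCCCCCCCCCCCCCC(=O)C(C)=O | intermediate
6 | diethyl oxalate | CCOC(=O)C(=O)OCC | starting material
7 | ethyl 2,4,5-trioxopentacosanoate (in the flask as its sodium enolate) | CCCCCCCCCCCCCCCCCCCCC(=O)C(=O)CC(=O)C(=O)OCC | intermediate
8 | disodium 3-nonadecyl-1,4-benzoquinone-2,5-diolate | CCCCCCCCCCCCCCCCCCCC1=C([O-])C(=O)C=C([O-])C1=O.[Na+].[Na+] | intermediate
9 | 2,5-dihydroxy-3-nonadecyl-1,4-benzoquinone | CCCCCCCCCCCCCCCCCCCC1=C(O)C(=O)C=C(O)C1=O | intermediate
10 | irisoquin-C, 2-hydroxy-5-methoxy-3-nonadecyl-1,4-benzoquinone | CCCCCCCCCCCCCCCCCCCC1=C(O)C(=O)C=C(OC)C1=O | target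

**Total step count:** 4. **Longest linear sequence:** 4 steps.

**Steps most likely to fail**

1. Step 3.
   - Risk: aldol self-condensation or alkoxide-induced rearrangement of the diketone may outrun the first acylation. A second intermolecular oxalylation may compete with ring closure. The sequence may also stall before the Dieckmann-type closure.
   - Fallback (known chemistry, chain put on a preformed ring): it sets out from 2 and comes back at 9. E2 elimination of 2 with KOt-Bu in THF should give icos-1-ene F1. Ozonolysis in CH2Cl2–MeOH at −78 °C with Me2S work-up removes the terminal carbon and gives nonadecanal F2. Organocatalytic three-component reductive alkylation then follows, using commercial 2,5-dihydroxy-1,4-benzoquinone in excess, F2, Hantzsch ester and L-proline in CH2Cl2. It runs by Knoevenagel condensation at a free ring C–H and then transfer hydrogenation, and it should deliver 9.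

2. Step 2.
   - Risk: over-oxidation with cleavage of the C2–C3 bond, or slow turnover because the waxy alkyne stays out of reach of the aqueous oxidant.
   - Fallback (the two oxygens are installed first and the oxidation level is raised afterwards): it sets out from 4 and comes back at 5. Semi-hydrogenation over Pd on CaCO3 poisoned with Pb(OAc)2, with quinoline, should give (Z)-tricos-2-ene F3. Upjohn dihydroxylation (OsO4 cat., NMO, acetone–H2O–THF) adds both hydroxyls syn and gives racemic (2R,3S)-tricosane-2,3-diol F4. A double Swern oxidation ((COCl)2, DMSO, Et3N, CH2Cl2, −78 °C) takes the diol to 5 without C–C cleavage and erases both stereocentres.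

3. Step 4.
   - Risk: loss of site selectivity through etherification of both hydroxyls on long heating, or sluggish exchange because of poor solubility.
   - Fallback: it sets out from 9 and comes back at 10. The O–CH3 bond is made instead of the C5–O bond, and the choice between the hydroxyls rests on acidity rather than on access to a ring carbon. One equivalent of NaHCO3 in DMF should ionise only the HO–C5=C6–C1=O vinylogous acid, whose central carbon C6 lacks the donor alkyl group. SN2 methylation of this mono-anion with MeI should give 10, since attack through either oxygen of the ambident O5/O1 anion leads, after a proton shift, to the same quinone. No new compound is made on this way (F0).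

**Further compounds**
F1 | step 3 | icos-1-ene | CCCCCCCCCCCCCCCCCCC=C
F2 | step 3 | nonadecanal | CCCCCCCCCCCCCCCCCCC=O
F3 | step 2 | (Z)-tricos-2-ene | C/C=C\CCCCCCCCCCCCCCCCCCCC
F4 | step 2 | rac-(2R,3S)-tricosane-2,3-diol (one enantiomer drawn) | C[C@@H](O)[C@@H](O)CCCCCCCCCCCCCCCCCCCC
F0 | step 4 | none | none
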